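**Retrosynthetic overview**

- The butenolide is closed last, by ketenylidenephosphorane cyclisation of a C13 α-ketol; the C11–C12 bond comes from alkylating a silyloxyacetone hydrazone aza-enolate with a C11 allylic bromide.
- The bromide derives from a bicyclic 6-oxo-Δ7 C11-ester: α-face hydride sets 6β-OH, the ester draws the olefin to C8=C9, then ester → CH2OH → CH2Br.
- The bicyclic enone ester derives from an acyclic keto alkylidene acetoacetate in one amine-catalysed operation: the C5–C10 Michael bond closes ring A first, the C7–C8 aldol condensation closes ring B second.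
- The acyclic precursor derives from mesityl oxide and a chloro-ketal Grignard reagent (conjugate addition, C3–C4) and methyl acetoacetate (Knoevenagel, C9=C10); the C6 carbonyl travels as a methallyl olefin until ozonolysis, so the condensation meets only one ketone.
- Feature used (labdane numbering): the oxygen on C6 sits between C5 of the ring A/B fusion and C7 of ring B. As a ketone it makes both carbons donors, so one methyl ketone can reach C10 and C8 of a unit that brings C8, C9, C11 and the C8 methyl.

Key step: step 5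

Assumption: the amine–thiourea is used as the enantiomer that delivers the (5S,10S) series. The olefin geometry of the alkylidene acetoacetates does not matter.

**Route**

Step 1
Reactants: 1 mesityl oxide; 2 2-(3-chloropropyl)-2-methyl-1,3-dioxolane
Product: 5 4,4-dimethyl-7-(2-methyl-1,3-dioxolan-2-yl)heptan-2-one, via Grignard reagent 3 (not isolated), via silyl enol ether 4 (not isolated)
Conditions: 2, Mg, THF, 60 °C; then CuBr·SMe2 (5 mol%), 1, Me3SiCl, THF, −40 → 0 °C; then K2CO3, MeOH, rt
Reagents that add atoms: none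
Why: Copper-catalysed conjugate addition of a Grignard reagent, accelerated by Me3SiCl, places the alkyl chain on the β,β-disubstituted carbon and creates the C4 quaternary centre; basic methanolysis of the silyl enol ether leaves the dioxolane intact.

Step 2
Reactants: 5 4,4-dimethyl-7-(2-methyl-1,3-dioxolan-2-yl)heptan-2-one
Product: 7 6,6,8-trimethylnon-8-en-2-one, via alkene ketal 6 (not isolated)
Conditions: Ph3PCH3Br, KOt-Bu, THF, 0 → 65 °C; then pyridinium p-toluenesulfonate, THF–H2O, 50 °C
Reagents that add atoms: methyltriphenylphosphonium bromide, C[P+](c1ccccc1)(c1ccccc1)c1ccccc1.[Br-]; water, O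
Why: Wittig methylenation turns the neopentyl-type ketone (future C6) into a methallyl group that cannot take part in the coming condensation; buffered acid then hydrolyses the dioxolane much faster than it protonates the 1,1-disubstituted olefin.

Step 3
Reactants: 7 6,6,8-trimethylnon-8-en-2-one; 8 methyl acetoacetate
Product: 9 methyl (2Z)-2-acetyl-3,7,7,9-tetramethyldeca-2,9-dienoate (2E isomer also present)
Conditions: TiCl4, pyridine, THF, 0 °C → rt
Reagents that add atoms: none
Why: TiCl4/pyridine-mediated Knoevenagel condensation of a methyl ketone with a β-keto ester; 7 has a single carbonyl, so no choice between two ketones arises.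

Step 4
Reactants: 9 methyl (2Z)-2-acetyl-3,7,7,9-tetramethyldeca-2,9-dienoate
Product: 11 methyl (2Z)-2-acetyl-3,7,7-trimethyl-9-oxodec-2-enoate (2E isomer also present), via ozonide 10 (not isolated)
Conditions: O3, CH2Cl2, −78 °C (Sudan Red 7B end point); then Me2S, −78 °C → rt
Reagents that add atoms: ozone, [O-][O+]=O
Why: Ozonolysis with reductive work-up; electrophilic ozone should cleave the electron-rich 1,1-disubstituted olefin far faster than the tetrasubstituted, doubly acceptor-substituted alkylidene, and the dye marks the end point.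

Step 5
Reactants: 11 methyl (2Z)-2-acetyl-3,7,7-trimethyl-9-oxodec-2-enoate
Product: 14 methyl (5S,9S,10S)-6-oxodrim-7-en-11-oate, via Michael adduct 12 (not isolated), via aldol adduct 13 (not isolated)
Conditions: 1-(trans-2-aminocyclohexyl)-3-[3,5-bis(trifluoromethyl)phenyl]thiourea (20 mol%; the enantiomer that gives the 5S,10S enone), PhCO2H (20 mol%), toluene, 40 → 80 °C
Reagents that add atoms: none
Why: Proposed new method: the primary amine condenses with the C6 methyl ketone and the C5 enamine adds to C10 of the thiourea-bound alkylidene acetoacetate (6-(enolexo)-exo-trig, ring A); the resulting C6 imine tautomerises to the C7 enamine, which attacks the C8 acetyl carbonyl (6-(enolendo)-exo-trig, ring B), and dehydration with hydrolysis should release enone 14. The closest known reaction types are amine-catalysed intramolecular Michael–aldol (Robinson-type) annulations and enamine conjugate additions to alkylidene 1,3-dicarbonyl compounds; the untested element is the quaternary C10 formed from a ketone-derived, tetrasubstituted acceptor. C10 is set by the catalyst, whose thiourea holds the 1,3-dicarbonyl by hydrogen bonding and so fixes the enantioface met by the tethered enamine, in a chair with the C9 branch equatorial and the C10 methyl axial; C5 follows from that chair and, being α to the C6 carbonyl, can settle to the trans-fused isomer; C9 is epimerisable and is erased in step 7. The Michael step needs the C5 and not the C7 enamine, which the tether secures because C7 attack at C10 would close an eight-membered ring. The aldol step needs C7→C8 and not C8-methyl→C6, which is secured because the C7 enamine is already present on the C6 imine and the C6 carbonyl sits on C5 between two quaternary carbons. Both olefin isomers of 11, and any deconjugated isomer, should equilibrate to the same reactive species.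

Step 6
Reactants: 14 methyl (5S,9S,10S)-6-oxodrim-7-en-11-oate
Product: 15 methyl (5S,6R,9S,10S)-6β-hydroxydrim-7-en-11-oate
Conditions: NaBH4, CeCl3·7H2O, MeOH, −40 → 0 °C
Reagents that add atoms: none
Why: Luche reduction gives 1,2-reduction only; hydride should enter from the α face because the β face of C6 is screened by the syn-axial methyl groups on C10 and C4, which sets the 6β (6R) carbinol.

Step 7
Reactants: 15 methyl (5S,6R,9S,10S)-6β-hydroxydrim-7-en-11-oate
Product: 16 methyl (5S,6R,10S)-6β-hydroxydrim-8-en-11-oate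
Conditions: NaOMe, MeOH, 50 °C
Reagents that add atoms: none
Why: Base-mediated isomerisation of a β,γ- to an α,β-unsaturated ester through the dienolate (deprotonation at C9, protonation at C7) should move the olefin to the tetrasubstituted, ester-conjugated C8=C9 position and remove the C9 stereocentre.

Step 8
Reactants: 16 methyl (5S,6R,10S)-6β-hydroxydrim-8-en-11-oate
Product: 17 (5S,6R,10S)-drim-8-ene-6β,11-diol
Conditions: i-Bu2AlH, CH2Cl2, −78 → 0 °C
Reagents that add atoms: none
Why: Aluminium hydride reduction of the conjugated ester to the primary allylic alcohol; the free 6β-hydroxyl only consumes one equivalent of hydride.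

Step 9
Reactants: 17 (5S,6R,10S)-drim-8-ene-6β,11-diol
Product: 18 (5S,6R,10S)-11-bromodrim-8-en-6β-ol
Conditions: CBr4, PPh3, 2,6-lutidine, CH2Cl2, 0 °C
Reagents that add atoms: carbon tetrabromide, BrC(Br)(Br)Br
Why: Appel bromination should select the primary allylic hydroxyl, since the axial 6β-hydroxyl between two syn-axial methyl groups is too hindered to be activated and ring closure to a cyclic ether would need a bridgehead olefin; the bromide is used crude.

Step 10
Reactants: 19 1-[(tert-butyldimethylsilyl)oxy]propan-2-one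
Product: 20 1-[(tert-butyldimethylsilyl)oxy]propan-2-one N,N-dimethylhydrazone
Conditions: Me2NNH2, AcOH (cat.), EtOH, 78 °C
Reagents that add atoms: N,N-dimethylhydrazine, CN(C)N
Why: Hydrazone formation from a ketone gives a regiodefined enolate equivalent of silyloxyacetone.

Step 11
Reactants: 18 (5S,6R,10S)-11-bromodrim-8-en-6β-ol; 20 1-[(tert-butyldimethylsilyl)oxy]propan-2-one N,N-dimethylhydrazone
Product: 23 (5S,6R,10S)-16-[(tert-butyldimethylsilyl)oxy]-6β-hydroxy-14,15-dinorlabd-8-en-13-one, via lithiated hydrazone 21 (not isolated), via alkylated hydrazone 22 (not isolated)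
Conditions: 20 (3 equiv), LiN(i-Pr)2, THF, 0 °C; then 18, −78 → 0 °C; then aq. oxalic acid, Et2O, rt
Reagents that add atoms: water, O
Why: Hydrazone aza-enolate alkylation: kinetic deprotonation at the methyl group (less substituted, away from the silyloxy group) and SN2 displacement of the allylic bromide form C11–C12, the excess aza-enolate taking up the hydroxyl proton; two-phase oxalic acid hydrolysis then frees the ketone without cleaving the silyl ether.

Step 12
Reactants: 23 (5S,6R,10S)-16-[(tert-butyldimethylsilyl)oxy]-6β-hydroxy-14,15-dinorlabd-8-en-13-one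
Product: 24 (5S,6R,10S)-6β-acetoxy-16-[(tert-butyldimethylsilyl)oxy]-14,15-dinorlabd-8-en-13-one
Conditions: Ac2O, DMAP, Et3N, CH2Cl2, 40 °C
Reagents that add atoms: acetic anhydride, CC(=O)OC(C)=O
Why: DMAP-catalysed acylation of the hindered axial 6β-alcohol, done while the primary hydroxyl is still silylated so that the two hydroxyls never compete.

Step 13
Reactants: 24 (5S,6R,10S)-6β-acetoxy-16-[(tert-butyldimethylsilyl)oxy]-14,15-dinorlabd-8-en-13-one
Product: 25 (5S,6R,10S)-6β-acetoxy-16-hydroxy-14,15-dinorlabd-8-en-13-one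
Conditions: HF·pyridine, THF, 0 °C → rt
Reagents that add atoms: none
Why: Fluoride desilylation under mildly acidic conditions should spare the acetate and the α-ketol.

Step 14
Reactants: 25 (5S,6R,10S)-6β-acetoxy-16-hydroxy-14,15-dinorlabd-8-en-13-one
Product: 27 (5S,6R,10S)-6β-acetoxylabda-8,13-dien-15,16-olide, via ester ylide 26 (not isolated)
Conditions: Ph3P=C=C=O, toluene, 110 °C
Reagents that add atoms: ketenylidenetriphenylphosphorane, O=C=C=P(c1ccccc1)(c1ccccc1)c1ccccc1
Why: The primary hydroxyl adds to the cumulated ylide to give an ester-stabilised phosphorane, which closes the butenolide by intramolecular Wittig olefination of the C13 ketone.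

**Compound list**

1 | mesityl oxide (4-methylpent-3-en-2-one) | CC(=O)C=C(C)C | starting material
2 | 2-(3-chloropropyl)-2-methyl-1,3-dioxolane | CC1(CCCCl)OCCO1 | starting material
3 | [3-(2-methyl-1,3-dioxolan-2-yl)propyl]magnesium chloride | CC1(CCC[Mg]Cl)OCCO1 | intermediate (not isolated)
4 | trimethylsilyl enol ether of 5 (2-silyloxy-2-ene; olefin geometry not defined) | CC(O[Si](C)(C)C)=CC(C)(C)CCCC1(C)OCCO1 | intermediate (not isolated)
5 | 4,4-dimethyl-7-(2-methyl-1,3-dioxolan-2-yl)heptan-2-one | CC(=O)CC(C)(C)CCCC1(C)OCCO1 | intermediate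
6 | 2-methyl-2-(4,4,6-trimethylhept-6-en-1-yl)-1,3-dioxolane | C=C(C)CC(C)(C)CCCC1(C)OCCO1 | intermediate (not isolated)
7 | 6,6,8-trimethylnon-8-en-2-one | C=C(C)CC(C)(C)CCCC(C)=O | intermediate
8 | methyl acetoacetate | COC(=O)CC(C)=O | starting material
9 | methyl (2Z)-2-acetyl-3,7,7,9-tetramethyldeca-2,9-dienoate (2E isomer also present) | C=C(C)CC(C)(C)CCC/C(C)=C(/C(C)=O)C(=O)OC | intermediate
10 | methyl (2Z)-2-acetyl-3,7,7-trimethyl-8-(3-methyl-1,2,4-trioxolan-3-yl)oct-2-enoate | CC1(CC(C)(C)CCC/C(C)=C(/C(C)=O)C(=O)OC)OCOO1 | intermediate (not isolated)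
11 | methyl (2Z)-2-acetyl-3,7,7-trimethyl-9-oxodec-2-enoate (2E isomer also present) | CC(=O)CC(C)(C)CCC/C(C)=C(/C(C)=O)C(=O)OC | intermediate (key-step precursor)
12 | methyl 2-[(1S,2S)-2-acetyl-1,3,3-trimethylcyclohexyl]-3-oxobutanoate (C2 of the butanoate not defined) | COC(=O)C(C(C)=O)[C@@]1(C)CCCC(C)(C)[C@@H]1C(C)=O | intermediate (not isolated)
13 | methyl (5S,10S)-8-hydroxy-6-oxodriman-11-oate (C8 and C9 not defined) | O=C1CC(C)(O)C(C(=O)OC)[C@@]2(C)CCCC(C)(C)[C@H]12 | intermediate (not isolated)
14 | methyl (5S,9S,10S)-6-oxodrim-7-en-11-oate; methyl (1S,4aS,8aS)-2,5,5,8a-tetramethyl-4-oxo-1,4,4a,5,6,7,8,8a-octahydronaphthalene-1-carboxylate | O=C1C=C(C)[C@H](C(=O)OC)[C@@]2(C)CCCC(C)(C)[C@H]12 | intermediate (key-step product)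
15 | methyl (5S,6R,9S,10S)-6β-hydroxydrim-7-en-11-oate | O[C@@H]1C=C(C)[C@H](C(=O)OC)[C@@]2(C)CCCC(C)(C)[C@H]12 | intermediate
16 | methyl (5S,6R,10S)-6β-hydroxydrim-8-en-11-oate | O[C@@H]1CC(C)=C(C(=O)OC)[C@@]2(C)CCCC(C)(C)[C@H]12 | intermediate
17 | (5S,6R,10S)-drim-8-ene-6β,11-diol | O[C@@H]1CC(C)=C(CO)[C@@]2(C)CCCC(C)(C)[C@H]12 | intermediate
18 | (5S,6R,10S)-11-bromodrim-8-en-6β-ol | O[C@@H]1CC(C)=C(CBr)[C@@]2(C)CCCC(C)(C)[C@H]12 | intermediate
19 | 1-[(tert-butyldimethylsilyl)oxy]propan-2-one | CC(=O)CO[Si](C)(C)C(C)(C)C | starting material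
20 | 1-[(tert-butyldimethylsilyl)oxy]propan-2-one N,N-dimethylhydrazone | CC(=NN(C)C)CO[Si](C)(C)C(C)(C)C | intermediate
21 | lithium aza-enolate of 20, metalated at the methyl carbon | [Li]CC(=NN(C)C)CO[Si](C)(C)C(C)(C)C | intermediate (not isolated)
22 | (5S,6R,10S)-16-[(tert-butyldimethylsilyl)oxy]-6β-hydroxy-14,15-dinorlabd-8-en-13-one N,N-dimethylhydrazone | O[C@@H]1CC(C)=C(CCC(=NN(C)C)CO[Si](C)(C)C(C)(C)C)[C@@]2(C)CCCC(C)(C)[C@H]12 | intermediate (not isolated)
23 | (5S,6R,10S)-16-[(tert-butyldimethylsilyl)oxy]-6β-hydroxy-14,15-dinorlabd-8-en-13-one | O[C@@H]1CC(C)=C(CCC(=O)CO[Si](C)(C)C(C)(C)C)[C@@]2(C)CCCC(C)(C)[C@H]12 | intermediate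
24 | (5S,6R,10S)-6β-acetoxy-16-[(tert-butyldimethylsilyl)oxy]-14,15-dinorlabd-8-en-13-one | CC(=O)O[C@@H]1CC(C)=C(CCC(=O)CO[Si](C)(C)C(C)(C)C)[C@@]2(C)CCCC(C)(C)[C@H]12 | intermediate
25 | (5S,6R,10S)-6β-acetoxy-16-hydroxy-14,15-dinorlabd-8-en-13-one | CC(=O)O[C@@H]1CC(C)=C(CCC(=O)CO)[C@@]2(C)CCCC(C)(C)[C@H]12 | intermediate
26 | (triphenylphosphoranylidene)acetate ester of 25 at O16 | CC(=O)O[C@@H]1CC(C)=C(CCC(=O)COC(=O)C=P(c3ccccc3)(c3ccccc3)c3ccccc3)[C@@]2(C)CCCC(C)(C)[C@H]12 | intermediate (not isolated)
27 | (5S,6R,10S)-6β-acetoxylabda-8,13-dien-15,16-olide (CNP0128495.1) | CC(=O)O[C@@H]1CC(C)=C(CCC2=CC(=O)OC2)[C@@]2(C)CCCC(C)(C)[C@H]12 | target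

**Step count**

Total: 14 steps. Longest linear sequence: 13 steps (steps 1–9 and 11–14, from mesityl oxide and the chloro-ketal); step 10 is a one-step side branch.

**Steps most likely to fail**

Step 5 (key step). The primary amine may add to the alkylidene and cleave it by retro-Knoevenagel fragmentation, the C5 enamine may not reach the tetrasubstituted C10, or facial discrimination at C10 may be weak. Fallback: setting out from 11, KOt-Bu in t-BuOH–THF brings about the same two closures through the potassium enolate (base-mediated Michael addition and aldol condensation, a known annulation type that uses no nucleophilic amine). This should give racemic methyl 6-oxodrim-7-en-11-oate F1 as the trans-fused isomer. Resolution of F1 by preparative chromatography on a chiral stationary phase (cellulose tris(3,5-dimethylphenylcarbamate)) returns to the route at 14.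

Step 11. The hydrazone may be deprotonated at the silyloxymethylene carbon instead of the methyl carbon, or the hindered allylic bromide may undergo elimination or allylic transposition instead of direct substitution. Fallback: setting out from 18, alkylation with the dianion of methyl acetoacetate (NaH, then n-BuLi, THF, 0 °C; excess), which reacts only at its terminal carbon, should give methyl (5S,6R,10S)-6β-hydroxy-13-oxo-16-norlabd-8-en-15-oate F2. NaH and PhNTf2 convert it to the (13Z)-enol triflate F3. Stille coupling with Bu3SnCH2OH (Pd(PPh3)4, LiCl, dioxane, 100 °C) gives methyl (13Z)-6β,16-dihydroxylabda-8,13-dien-15-oate F4, which lactonises in the flask to (5S,6R,10S)-6β-hydroxylabda-8,13-dien-15,16-olide F5. Acetylation (Ac2O, DMAP, pyridine) returns to the route at 27.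

Step 7. The olefin equilibrium may lie on the wrong side, or the C6 oxygen may be lost by vinylogous β-elimination from the dienolate. Fallback: setting out from 15, i-Bu2AlH reduction gives (5S,6R,9S,10R)-drim-7-ene-6β,11-diol F6. Selective oxidation of the primary hydroxyl (TEMPO, PhI(OAc)2, CH2Cl2) gives (5S,6R,9S,10S)-6β-hydroxydrim-7-en-11-al F7. This aldehyde is more acidic and more strongly conjugating than the ester, so DBU at rt should isomerise it to (5S,6R,10S)-6β-hydroxydrim-8-en-11-al F8. Reduction (NaBH4, CeCl3·7H2O, MeOH) returns to the route at 17.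

**Further compounds**

F1 | step 5 | racemic methyl 6-oxodrim-7-en-11-oate (trans-fused, both enantiomers) | O=C1C=C(C)[C@H](C(=O)OC)[C@@]2(C)CCCC(C)(C)[C@H]12.O=C1C=C(C)[C@@H](C(=O)OC)[C@]2(C)CCCC(C)(C)[C@@H]12
F2 | step 11 | methyl (5S,6R,10S)-6β-hydroxy-13-oxo-16-norlabd-8-en-15-oate | O[C@@H]1CC(C)=C(CCC(=O)CC(=O)OC)[C@@]2(C)CCCC(C)(C)[C@H]12
F3 | step 11 | methyl (5S,6R,10S,13Z)-6β-hydroxy-13-[(trifluoromethanesulfonyl)oxy]-16-norlabda-8,13-dien-15-oate | O[C@@H]1CC(C)=C(CC/C(OS(=O)(=O)C(F)(F)F)=C/C(=O)OC)[C@@]2(C)CCCC(C)(C)[C@H]12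
F4 | step 11 | methyl (5S,6R,10S,13Z)-6β,16-dihydroxylabda-8,13-dien-15-oate | O[C@@H]1CC(C)=C(CC/C(CO)=C/C(=O)OC)[C@@]2(C)CCCC(C)(C)[C@H]12
F5 | step 11 | (5S,6R,10S)-6β-hydroxylabda-8,13-dien-15,16-olide | O[C@@H]1CC(C)=C(CCC3=CC(=O)OC3)[C@@]2(C)CCCC(C)(C)[C@H]12
F6 | step 7 | (5S,6R,9S,10R)-drim-7-ene-6β,11-diol | O[C@@H]1C=C(C)[C@H](CO)[C@@]2(C)CCCC(C)(C)[C@H]12
F7 | step 7 | (5S,6R,9S,10S)-6β-hydroxydrim-7-en-11-al | O[C@@H]1C=C(C)[C@H](C=O)[C@@]2(C)CCCC(C)(C)[C@H]12
F8 | step 7 | (5S,6R,10S)-6β-hydroxydrim-8-en-11-al | O[C@@H]1CC(C)=C(C=O)[C@@]2(C)CCCC(C)(C)[C@H]12
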